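The trimer is cut at the C4–C4a bond of the bottom epigallocatechin unit. Ring C of that unit is closed last by a gold-catalysed Friedel–Crafts opening of a terminal epoxide. The ring-A carbon ortho to O1 (future C4a, the only free ortho carbon because C8 already carries C4 of the galloylated middle unit) attacks the epoxide CH2. This creates the C4 methylene and releases the 3-hydroxyl, with C2 and C3 set beforehand. The precursor is the fully benzylated top–middle dimer whose C4-bound 2-hydroxy-4,6-bis(benzyloxy)phenyl ring is etherified, with inversion, by a (1S,2R)-epoxy alcohol. Both flavan units come from epigallocatechin; a 4-benzylsulfanyl group keeps the middle C4 latent until needed.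

Key step: step 11

Remark: the stereodescriptors of 14 and 15 were checked atom by atom against 16 and agree with it. All three units are 2R with 2,3-cis geometry, and both interflavan bonds are 3,4-trans (4β). The epoxy alcohol therefore has to be the erythro (1S,2R) isomer, which is the L-(+)-tartrate product.

Step 1
Reactants: 1 (−)-epigallocatechin
Product: 2 5,7,3',4',5'-penta-O-benzyl-(−)-epigallocatechin
Conditions: BnBr (5.5 equiv), K2CO3, DMF (degassed, Ar), 0 °C → rt
Reagents that add atoms: benzyl bromide, BrCc1ccccc1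
Why: Williamson etherification in which carbonate deprotonates only the five phenols, so the aliphatic 3-hydroxyl stays free and C2/C3 are untouched, while exclusion of oxygen protects the pyrogallol ring.

Step 2
Reactants: 2 5,7,3',4',5'-penta-O-benzyl-(−)-epigallocatechin
Product: 3 (2R,3R,4S)-5,7,3',4',5'-penta-O-benzyl-4-(2-ethoxyethoxy)epigallocatechin (4β ether, 3-OH free)
Conditions: DDQ (2 equiv), HOCH2CH2OEt (5 equiv), CH2Cl2, rt
Reagents that add atoms: 2-ethoxyethanol, CCOCCO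
Why: DDQ benzylic oxidation (hydride abstraction at C4) gives the ring-A-stabilised cation, which the alcohol should trap on the face opposite the cis 2-aryl and 3-hydroxyl groups, setting C4 as the 3,4-trans (4β) ether by substrate control.

Step 3
Reactants: 3 4β-(2-ethoxyethoxy) pentabenzyl ether
Product: 4 3,5,7,3',4',5'-hexa-O-benzyl-4β-(2-ethoxyethoxy)epigallocatechin (top-unit electrophile)
Conditions: NaH, BnBr, nBu4NI (cat.), THF/DMF, 0 °C → rt
Reagents that add atoms: benzyl bromide, BrCc1ccccc1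
Why: Williamson etherification of the secondary alkoxide, which protects the top 3-hydroxyl for the later Mitsunobu step without touching a stereocentre or the C4 ether.

Step 4
Reactants: 3 4β-(2-ethoxyethoxy) pentabenzyl ether
Product: 5 (2R,3S,4S)-5,7,3',4',5'-penta-O-benzyl-4-(benzylsulfanyl)epigallocatechin (4β sulfide, 3-OH free)
Conditions: BnSH (10 equiv), BF3·OEt2 (0.2 equiv), CH2Cl2, −78 → −20 °C
Reagents that add atoms: phenylmethanethiol, SCc1ccccc1
Why: Lewis-acid SN1 exchange of the thiolysis type, in which the boron acid ionises the C4 ether and the excess thiol adds trans to the 3-hydroxyl (4β), giving a sulfide that the hard acid does not reionise.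

Step 5
Reactants: 5 4β-benzylsulfanyl pentabenzyl ether; 6 3,4,5-tris(benzyloxy)benzoic acid
Product: 7 (2R,3S,4S)-5,7,3',4',5'-penta-O-benzyl-4-(benzylsulfanyl)epigallocatechin 3-O-[3,4,5-tris(benzyloxy)benzoate] (middle-unit nucleophile)
Conditions: DCC, DMAP (cat.), CH2Cl2, 0 °C → rt
Reagents that add atoms: none
Why: Steglich esterification acylates the 3-hydroxyl without breaking its C–O bond, so C3 keeps its configuration, and the sulfide and benzyl ethers are inert.

Step 6
Reactants: 4 top-unit electrophile; 7 middle-unit nucleophile (3 equiv, excess recovered)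
Product: 8 hexa-O-benzyl-epigallocatechin-(4β→8)-[penta-O-benzyl-4β-(benzylsulfanyl)epigallocatechin 3-O-(tri-O-benzylgallate)]
Conditions: Me3SiOTf (0.3 equiv), CH2Cl2, −78 °C; Et3N quench
Reagents that add atoms: none
Why: Lewis-acid Friedel–Crafts interflavan coupling in which the silyl triflate ionises only the C4 alkoxy group of 4 and C8 of 7 (the most nucleophilic carbon, flanked by O1 and the 7-benzyloxy group) attacks the cation trans to the 3-benzyloxy group, setting the top C4 as 4β, while the sulfide of 7 stays intact and the excess of 7 suppresses self-condensation of 4.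

Step 7
Reactants: 8 dimer sulfide; 9 3,5-dibenzyloxyphenol (5 equiv)
Product: 10 hexa-O-benzyl-epigallocatechin-(4β→8)-[penta-O-benzyl-4β-(2-hydroxy-4,6-bis(benzyloxy)phenyl)epigallocatechin 3-O-(tri-O-benzylgallate)]
Conditions: AgBF4 (2.5 equiv), THF, 0 °C, dark; aq NaHCO3
Reagents that add atoms: none
Why: thiophile-promoted SN1 Friedel–Crafts arylation in which monovalent silver removes the benzylsulfanyl group, the 3-O-galloyl carbonyl shields the α face so the arene enters trans (4β), and the phenol should react through the carbon ortho to OH (two such sites, each flanked by the small hydroxyl) as in acid-mediated C-alkylations of this phenol by benzylic cations.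

Step 8
Reactants: 11 3,4,5-tris(benzyloxy)benzaldehyde
Product: 12 rac-1-[3,4,5-tris(benzyloxy)phenyl]prop-2-en-1-ol
Conditions: CH2=CHMgBr, THF, −78 → 0 °C; aq NH4Cl
Reagents that add atoms: vinylmagnesium bromide, C=C[Mg]Br
Why: Grignard 1,2-addition to the aldehyde gives the racemic aryl vinyl carbinol needed for resolution.

Step 9
Reactants: 12 racemic aryl vinyl carbinol
Product: 13 (1S,2R)-2,3-epoxy-1-[3,4,5-tris(benzyloxy)phenyl]propan-1-ol (erythro)
Conditions: Ti(OiPr)4 (0.15 equiv), L-(+)-DIPT (0.2 equiv), tBuOOH (0.5 equiv), 4 Å MS, CH2Cl2, −20 °C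
Reagents that add atoms: tert-butyl hydroperoxide, CC(C)(C)OO
Why: Sharpless kinetic resolution by asymmetric epoxidation, in which the L-(+)-tartrate titanium catalyst epoxidises the (R)-alcohol fast on the tartrate-defined alkene face to give the erythro epoxy alcohol (oxirane carbon R, carbinol S) and leaves the (S)-alcohol, with the half equivalent of oxidant capping conversion.

Step 10
Reactants: 10 dimer phenol; 13 (1S,2R)-epoxy alcohol (2 equiv)
Product: 14 aryl ether of 10 whose phenolic oxygen carries the (R)-[(2R)-oxiran-2-yl][3,4,5-tris(benzyloxy)phenyl]methyl group (threo epoxy ether)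
Conditions: PPh3, DIAD, toluene, 0 °C → rt
Reagents that add atoms: none
Why: Mitsunobu etherification in which SN2 attack of the phenoxide on the oxyphosphonium inverts the carbinol carbon (S to the R ether carbon, future C2) while the oxirane carbon (future C3) is untouched and the adjacent oxirane disfavours ionisation.

Step 11
Reactants: 14 epoxy aryl ether
Product: 15 nonadeca-O-benzyl epigallocatechin-(4β→8)-epigallocatechin 3-O-gallate-(4β→8)-epigallocatechin with free 3-OH on the bottom unit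
Conditions: AuCl3 (5 mol %), AgOTf (15 mol %), 4 Å MS, ClCH2CH2Cl (0.005 M), 0 °C → rt
Reagents that add atoms: none
Why: Cationic trivalent gold (AuCl3 activated by AgOTf) binds the oxirane oxygen, and the ring-A carbon ortho to the ether oxygen, activated by O1 (ortho), the 5-benzyloxy group (ortho) and the 7-benzyloxy group (para), attacks the terminal CH2 in an SN2-like Friedel–Crafts step, after which loss of the arenium proton and protodemetalation release the 3-hydroxyl. The closest known reaction type is the gold- or Lewis-acid-catalysed cycloalkylation of aryl glycidyl ethers to chroman-3-ols, including 2-aryl cases that give flavan-3-ols. Ring C closes in the 6-endo mode, by attack at the distal oxirane carbon so that both oxirane carbons end up in the new ring. No stereocentre is created, and C2 and C3 keep the configurations set in steps 9 and 10 because neither C–O bond at these carbons is broken. The step needs endo rather than 5-exo opening, no ionisation of the benzylic C2–O1 bond and a single arene position; the unhindered primary terminus, the inductive deactivation of the internal carbon, the mild catalyst at high dilution and low temperature, and the blocking of the other ortho carbon by C4 of the middle unit should secure these.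

Step 12
Reactants: 15 benzylated trimer
Product: 16 epigallocatechin-(4β→8)-epigallocatechin 3-O-gallate-(4β→8)-epigallocatechin (CNP0278699.1)
Conditions: H2 (1 atm), Pd(OH)2/C, THF/MeOH/H2O, rt
Reagents that add atoms: none
Why: catalytic hydrogenolysis should cleave all nineteen benzyl ethers under neutral conditions that leave the gallate ester, the interflavan bonds, the O1–C2 bonds and every stereocentre intact.

Compound list
1 | (−)-epigallocatechin | O[C@@H]1Cc2c(O)cc(O)cc2O[C@@H]1c1cc(O)c(O)c(O)c1 | starting material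
2 | 5,7,3',4',5'-penta-O-benzyl-(−)-epigallocatechin | O[C@@H]1Cc2c(OCc5ccccc5)cc(OCc5ccccc5)cc2O[C@@H]1c1cc(OCc5ccccc5)c(OCc5ccccc5)c(OCc5ccccc5)c1 | intermediate
3 | (2R,3R,4S)-5,7,3',4',5'-penta-O-benzyl-4-(2-ethoxyethoxy)epigallocatechin | O[C@@H]1[C@@H](OCCOCC)c2c(OCc5ccccc5)cc(OCc5ccccc5)cc2O[C@@H]1c1cc(OCc5ccccc5)c(OCc5ccccc5)c(OCc5ccccc5)c1 | intermediate
4 | 3,5,7,3',4',5'-hexa-O-benzyl-4β-(2-ethoxyethoxy)epigallocatechin | c5ccccc5CO[C@@H]1[C@@H](OCCOCC)c2c(OCc5ccccc5)cc(OCc5ccccc5)cc2O[C@@H]1c1cc(OCc5ccccc5)c(OCc5ccccc5)c(OCc5ccccc5)c1 | intermediate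
5 | (2R,3S,4S)-5,7,3',4',5'-penta-O-benzyl-4-(benzylsulfanyl)epigallocatechin | O[C@@H]1[C@@H](SCc5ccccc5)c2c(OCc5ccccc5)cc(OCc5ccccc5)cc2O[C@@H]1c1cc(OCc5ccccc5)c(OCc5ccccc5)c(OCc5ccccc5)c1 | intermediate
6 | 3,4,5-tris(benzyloxy)benzoic acid | OC(=O)c1cc(OCc5ccccc5)c(OCc5ccccc5)c(OCc5ccccc5)c1 | starting material
7 | 5,7,3',4',5'-penta-O-benzyl-4β-(benzylsulfanyl)epigallocatechin 3-O-[3,4,5-tris(benzyloxy)benzoate] | O=C(O[C@@H]1[C@@H](SCc5ccccc5)c2c(OCc5ccccc5)cc(OCc5ccccc5)cc2O[C@@H]1c1cc(OCc5ccccc5)c(OCc5ccccc5)c(OCc5ccccc5)c1)c1cc(OCc5ccccc5)c(OCc5ccccc5)c(OCc5ccccc5)c1 | intermediate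
8 | hexa-O-benzyl-epigallocatechin-(4β→8)-[penta-O-benzyl-4β-(benzylsulfanyl)epigallocatechin 3-O-(tri-O-benzylgallate)] | O=C(O[C@@H]1[C@@H](SCc5ccccc5)c2c(OCc5ccccc5)cc(OCc5ccccc5)c([C@H]3c4c(OCc5ccccc5)cc(OCc5ccccc5)cc4O[C@H](c4cc(OCc5ccccc5)c(OCc5ccccc5)c(OCc5ccccc5)c4)[C@@H]3OCc5ccccc5)c2O[C@@H]1c1cc(OCc5ccccc5)c(OCc5ccccc5)c(OCc5ccccc5)c1)c1cc(OCc5ccccc5)c(OCc5ccccc5)c(OCc5ccccc5)c1 | intermediate
9 | 3,5-dibenzyloxyphenol | Oc1cc(OCc2ccccc2)cc(OCc2ccccc2)c1 | starting material
10 | dimer of 8 with the 4β-benzylsulfanyl group replaced by a 4β-[2-hydroxy-4,6-bis(benzyloxy)phenyl] group | O=C(O[C@@H]1[C@@H](c2c(OCc5ccccc5)cc(OCc5ccccc5)cc2O)c2c(OCc5ccccc5)cc(OCc5ccccc5)c([C@H]3c4c(OCc5ccccc5)cc(OCc5ccccc5)cc4O[C@H](c4cc(OCc5ccccc5)c(OCc5ccccc5)c(OCc5ccccc5)c4)[C@@H]3OCc5ccccc5)c2O[C@@H]1c1cc(OCc5ccccc5)c(OCc5ccccc5)c(OCc5ccccc5)c1)c1cc(OCc5ccccc5)c(OCc5ccccc5)c(OCc5ccccc5)c1 | intermediate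
11 | 3,4,5-tris(benzyloxy)benzaldehyde | O=Cc1cc(OCc2ccccc2)c(OCc2ccccc2)c(OCc2ccccc2)c1 | starting material
12 | rac-1-[3,4,5-tris(benzyloxy)phenyl]prop-2-en-1-ol | OC(C=C)c1cc(OCc2ccccc2)c(OCc2ccccc2)c(OCc2ccccc2)c1 | intermediate
13 | (S)-[(2R)-oxiran-2-yl][3,4,5-tris(benzyloxy)phenyl]methanol, i.e. (1S,2R)-2,3-epoxy-1-arylpropan-1-ol | O[C@H]([C@H]1CO1)c1cc(OCc2ccccc2)c(OCc2ccccc2)c(OCc2ccccc2)c1 | intermediate
14 | ether of 10 carrying the (R)-[(2R)-oxiran-2-yl][3,4,5-tris(benzyloxy)phenyl]methyl group on the phenolic oxygen | O=C(O[C@@H]1[C@@H](c2c(OCc5ccccc5)cc(OCc5ccccc5)cc2O[C@H](c2cc(OCc5ccccc5)c(OCc5ccccc5)c(OCc5ccccc5)c2)[C@H]3CO3)c2c(OCc5ccccc5)cc(OCc5ccccc5)c([C@H]3c4c(OCc5ccccc5)cc(OCc5ccccc5)cc4O[C@H](c4cc(OCc5ccccc5)c(OCc5ccccc5)c(OCc5ccccc5)c4)[C@@H]3OCc5ccccc5)c2O[C@@H]1c1cc(OCc5ccccc5)c(OCc5ccccc5)c(OCc5ccccc5)c1)c1cc(OCc5ccccc5)c(OCc5ccccc5)c(OCc5ccccc5)c1 | intermediate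
15 | nonadeca-O-benzyl trimer with free bottom 3-OH | O=C(O[C@@H]1[C@@H](c2c(OCc5ccccc5)cc(OCc5ccccc5)c3c2O[C@H](c2cc(OCc5ccccc5)c(OCc5ccccc5)c(OCc5ccccc5)c2)[C@H](O)C3)c2c(OCc5ccccc5)cc(OCc5ccccc5)c([C@H]3c4c(OCc5ccccc5)cc(OCc5ccccc5)cc4O[C@H](c4cc(OCc5ccccc5)c(OCc5ccccc5)c(OCc5ccccc5)c4)[C@@H]3OCc5ccccc5)c2O[C@@H]1c1cc(OCc5ccccc5)c(OCc5ccccc5)c(OCc5ccccc5)c1)c1cc(OCc5ccccc5)c(OCc5ccccc5)c(OCc5ccccc5)c1 | intermediate
16 | epigallocatechin-(4β→8)-epigallocatechin 3-O-gallate-(4β→8)-epigallocatechin | O=C(O[C@@H]1[C@@H](c2c(O)cc(O)c3c2O[C@H](c2cc(O)c(O)c(O)c2)[C@H](O)C3)c2c(O)cc(O)c([C@H]3c4c(O)cc(O)cc4O[C@H](c4cc(O)c(O)c(O)c4)[C@@H]3O)c2O[C@@H]1c1cc(O)c(O)c(O)c1)c1cc(O)c(O)c(O)c1 | target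

Total step count: 12
Longest linear sequence: 9 steps (1, 2, 4, 5, 6, 7, 10, 11, 12)

Steps most likely to fail

Step 11 (key cyclisation). The activated oxirane may open at its internal carbon (5-exo closure to a dihydrobenzofuran), the benzylic C2–O1 ether may ionise and shed the side chain, or the acid may cleave an interflavan bond. The fallback forms the lower interflavan bond instead of ring C. It sets out from sulfide 8 and pentabenzyl ether 2. AgBF4 in THF at 0 °C ionises C4 of the middle unit of 8, and C8 of 2 (3 equiv) attacks trans to the galloyloxy group. This silver-promoted C4→C8 coupling gives 15 directly, where the route is rejoined before step 12. No new compound is made (F0).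

Step 10 (Mitsunobu). The ortho-substituted phenoxide may attack too slowly, so that the oxyphosphonium ionises at the benzylic carbon (erosion of configuration at the future C2) or alkylates the hydrazide. The fallback replaces redox activation by base-mediated phenoxide opening of a cis-epoxide and sets out from 10 and 11:
- Still–Gennari olefination of 11 (methyl bis(2,2,2-trifluoroethyl)phosphonoacetate, KN(SiMe3)2, 18-crown-6, THF, −78 °C) gives methyl (Z)-3-[3,4,5-tris(benzyloxy)phenyl]prop-2-enoate F1.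
- Reduction with iBu2AlH gives (Z)-3-[3,4,5-tris(benzyloxy)phenyl]prop-2-en-1-ol F2.
- Sharpless epoxidation (Ti(OiPr)4, D-(−)-DIPT, tBuOOH, CH2Cl2, −20 °C) gives [(2R,3S)-3-[3,4,5-tris(benzyloxy)phenyl]oxiran-2-yl]methanol F3.
- The cesium phenoxide of 10 (Cs2CO3, DMF, 60 °C) opens F3 at the benzylic carbon with inversion, giving the 3-aryloxy-3-aryl-propane-1,2-diol F4.
- Selective primary tosylation (TsCl, Et3N, Bu2SnO cat.) gives the monotosylate F5.
- NaH in THF at 0 °C closes the terminal oxirane with the C–O bond at the future C3 retained, which returns the route to 14.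

Step 7 (arylation with 9). The phenol may react through the carbon para to OH (between the two benzyloxy groups) or through oxygen, or the cation may be captured by the free C6/C8 positions of another dimer. The fallback uses a nucleophile whose three ring positions are equivalent and sets out from 8. Phloroglucinol (10 equiv) with AgBF4 in THF at 0 °C gives the 4β-(2,4,6-trihydroxyphenyl) dimer F6. Controlled benzylation (BnBr 2.1 equiv, K2CO3, DMF, rt) should then etherify the unhindered para hydroxyl and one of the two equivalent ortho hydroxyls, leaving the remaining hindered ortho hydroxyl free, which is 10.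

Further compounds
F0 | step 11 | none | none
F1 | step 10 | methyl (Z)-3-[3,4,5-tris(benzyloxy)phenyl]prop-2-enoate | COC(=O)/C=C\c1cc(OCc2ccccc2)c(OCc2ccccc2)c(OCc2ccccc2)c1
F2 | step 10 | (Z)-3-[3,4,5-tris(benzyloxy)phenyl]prop-2-en-1-ol | OC/C=C\c1cc(OCc2ccccc2)c(OCc2ccccc2)c(OCc2ccccc2)c1
F3 | step 10 | [(2R,3S)-3-[3,4,5-tris(benzyloxy)phenyl]oxiran-2-yl]methanol | OC[C@H]1O[C@H]1c1cc(OCc2ccccc2)c(OCc2ccccc2)c(OCc2ccccc2)c1
F4 | step 10 | ether of 10 carrying the (1R,2R)-2,3-dihydroxy-1-[3,4,5-tris(benzyloxy)phenyl]propyl group on the phenolic oxygen | O=C(O[C@@H]1[C@@H](c2c(OCc5ccccc5)cc(OCc5ccccc5)cc2O[C@H](c2cc(OCc5ccccc5)c(OCc5ccccc5)c(OCc5ccccc5)c2)[C@H](O)CO)c2c(OCc5ccccc5)cc(OCc5ccccc5)c([C@H]3c4c(OCc5ccccc5)cc(OCc5ccccc5)cc4O[C@H](c4cc(OCc5ccccc5)c(OCc5ccccc5)c(OCc5ccccc5)c4)[C@@H]3OCc5ccccc5)c2O[C@@H]1c1cc(OCc5ccccc5)c(OCc5ccccc5)c(OCc5ccccc5)c1)c1cc(OCc5ccccc5)c(OCc5ccccc5)c(OCc5ccccc5)c1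
F5 | step 10 | primary 4-methylbenzenesulfonate of diol F4 | O=C(O[C@@H]1[C@@H](c2c(OCc5ccccc5)cc(OCc5ccccc5)cc2O[C@H](c2cc(OCc5ccccc5)c(OCc5ccccc5)c(OCc5ccccc5)c2)[C@H](O)COS(=O)(=O)c6ccc(C)cc6)c2c(OCc5ccccc5)cc(OCc5ccccc5)c([C@H]3c4c(OCc5ccccc5)cc(OCc5ccccc5)cc4O[C@H](c4cc(OCc5ccccc5)c(OCc5ccccc5)c(OCc5ccccc5)c4)[C@@H]3OCc5ccccc5)c2O[C@@H]1c1cc(OCc5ccccc5)c(OCc5ccccc5)c(OCc5ccccc5)c1)c1cc(OCc5ccccc5)c(OCc5ccccc5)c(OCc5ccccc5)c1
F6 | step 7 | dimer of 8 with the 4β-benzylsulfanyl group replaced by a 4β-(2,4,6-trihydroxyphenyl) group | O=C(O[C@@H]1[C@@H](c2c(O)cc(O)cc2O)c2c(OCc5ccccc5)cc(OCc5ccccc5)c([C@H]3c4c(OCc5ccccc5)cc(OCc5ccccc5)cc4O[C@H](c4cc(OCc5ccccc5)c(OCc5ccccc5)c(OCc5ccccc5)c4)[C@@H]3OCc5ccccc5)c2O[C@@H]1c1cc(OCc5ccccc5)c(OCc5ccccc5)c(OCc5ccccc5)c1)c1cc(OCc5ccccc5)c(OCc5ccccc5)c(OCc5ccccc5)c1
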